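## The problem

The target is a flavan-3,4-diol. Benzene ring A is fused through C4a and C8a to dihydropyran ring C, which carries the 4-hydroxyphenyl ring B at C2 and hydroxyls at C3 and C4. Ring C holds three contiguous stereocentres, C2 (R), C3 (S) and C4 (S), in a 2,3-trans-3,4-cis arrangement. The C2/C3 pair has the pattern a trans-epoxide delivers in absolute form, whereas C4 has no handle of its own and is best set relative to C3 by 1,2-induction when the C4a–C4 bond is made. Ring A is fully differentiated (5-OMe, 7-OH, 8-prenyl, only C6 free), so the prenyl group must be placed between two oxygens and the C4 carbon between an oxygen and the methoxy group without regiochemical leakage. The molecule is fragile in three places. The C4 carbinol is benzylic to a 2,4,6-trioxygenated ring and ionises under acid to a quinone-methide-like cation, with epimerisation, solvolysis or capture by a second arene. The prenyl alkene cyclises onto the neighbouring 7-OH under acid and does not survive peracids, quinone oxidants or hydrogenolysis, and the free phenols are easily oxidised. The enabling feature is twofold. Ring A, detached at C4a–C4 and O1–C2, is 5-methoxy-2-prenylresorcinol, whose mirror plane through C2 and C5 makes its two OH/ortho-CH pairs identical. And C2, C3 and C4 all bear oxygen, so the three-carbon bridge has exactly the oxidation pattern of a 3-arylglycidic aldehyde.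

## Retrosynthesis

Target 15 is traced first to its 4'-O-silyl ether 14, cutting only the O–Si bond. A mask on the ring-B phenol is needed because, while C2 is still an epoxide carbon, a free para-hydroxyl would make that epoxide a quinone-methide precursor. A tert-butyldimethylsilyl ether leaves under buffered fluoride, which the C4 carbinol and the prenyl group tolerate, whereas acid-labile or hydrogenolysable groups would not. The 7-OH is left free: it is a spectator, and leaving it unprotected keeps the arene partner symmetric.

Ring C of 14 is cut at C4a–C4 and at O1–C2, giving resorcinol 6 and epoxy aldehyde 11. Forward, the reaction runs through aryloxytitanium 12 and epoxy carbinol 13. Cutting O1–C2 alone would leave the C4 carbinol and the C4a–C4 bond to be made earlier on a longer chain. Cutting C4a–C4 together with O1–C8a would need an ortho-difunctionalised ring A. The chosen cut uses only a C–H and an O–H of a symmetric arene and removes the ring, two skeletal bonds and the C4 stereocentre in one operation. The precursors are an achiral arene and a three-carbon piece whose two stereocentres come from one catalytic step. The forward reaction must deliver ortho regioselectivity, erythro induction at C4 from the epoxide carbon next to the aldehyde, 6-endo opening of the epoxide at the benzylic carbon with inversion, and conditions mild enough for the C4 carbinol.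

Resorcinol 6 is simplified by cutting the bond between C2 of the ring and the prenyl CH2, after re-protecting both phenols as methoxymethyl ethers (5). This leads to aryllithium 4, generated from bis-acetal 2, and prenyl bromide 3; 2 comes from 5-methoxyresorcinol 1. Direct electrophilic prenylation of 1 would give ring isomers and O-alkylation. Directed metalation places the carbon between the two strongest directing groups, and those same groups are removable. The forward steps must show selectivity for the doubly flanked position and for attack at the primary end of the allyl unit.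

Aldehyde 11 is taken back to epoxy alcohol 10, and the two C–O bonds of the epoxide are cut to reveal E-allylic alcohol 9. This maps onto titanium–tartrate epoxidation, which sets both stereocentres in one step with predictable sense. A dihydroxylation-based route would need further steps through a labile electron-rich benzylic halide to reach the epoxide. Alcohol 9 comes by reduction from silyl ether 8 and hence from methyl 4-hydroxycinnamate 7. The forward steps must preserve the E geometry and the acid-sensitive 4-silyloxyphenyl epoxide up to the coupling.

## Roads not taken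

Alternative 1: Both bonds to ring A are cut (C4a–C4 and C8a–O1), leaving ring C open at O1–C2. In the forward step CsF generates an aryne from silylaryl triflate A2. The carboxylate of acetonide acid A3 adds through oxygen at C8a, and the resulting aryl anion at C4a attacks the acyl carbon, giving ortho-hydroxyaryl ketone A1.
- Merits: the ring-A substitution pattern is fixed by the aryne precursor and owes nothing to symmetry; no sensitive epoxy aldehyde is handled; the C2/C3 oxygens come from a robust diol.
- Weak points: the step closes no ring and leaves C4 as a ketone. The 4β-carbinol then needs a selective reduction, and O1–C2 needs a separate closure with inversion among three hydroxyls. The acetonide and two methoxymethyl ethers must be removed with acid in the presence of the prenyl group and the ionisable C4 carbinol. A2 is a hexasubstituted benzene that needs a long synthesis with a differentiated 7-oxygen. The oxygen must add next to the prenyl group, which the 5-methoxy group favours electronically but the ortho substituent hinders.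
- Comparison: this road is better on regiochemical certainty in ring A. The chosen plan sets against that a coupling that closes ring C and sets C4 and C2 at once, roughly half the step count, and only one fluoride-labile protecting group at the end.

Alternative 2: Only the C4–O bond is cut, as a C–H oxidation of a complete flavan-3-ol. In the forward step 2,3-dichloro-5,6-dicyano-1,4-benzoquinone abstracts hydride from C4 of tert-butyl carbonate A5. The carbonate carbonyl oxygen on C3 captures the cation with loss of the tert-butyl group, giving cis-fused cyclic carbonate A4.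
- Merits: the 3,4-cis relationship is enforced by the five-membered tether, which is more secure than acyclic 1,2-induction. Here this road is better than the chosen one.
- Weak points: the whole 5-O-methylafzelechin skeleton with C2 and C3 set must be built first. The prenyl CH2 is benzylic and allylic and would not survive the quinone, so bromine stands in at C8. That requires a C8-versus-C6-selective bromination and a late prenylation next to the cyclic carbonate, then carbonate hydrolysis and two desilylations.
- Comparison: the chosen plan sets against the better C4 control a convergent assembly in which the prenyl group is present from the start, no oxidant touches the electron-rich ring, and the sequence is far shorter. Its 1,2-induction points in the required sense and has a stepwise fallback.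

Alternative 3: Ring A is built last by cutting C4a–C5 and C8–C8a. In the forward step the 1,1-dimethoxy-3-silyloxy diene A8, with the prenyl group on its nucleophilic terminus, adds across the sulfinyl enone of dihydropyranone A7. Loss of benzenesulfenic acid, methanol and the silyl group then aromatises the adduct to dihydroflavonol A6.
- Merits: the 5-OMe/7-OH/8-prenyl pattern follows from the polarity of the diene, so no arene regiochemistry question arises; C2 and C3 are set beforehand; the C4 ketone is robust.
- Weak points: C4 is deferred to a ketone reduction that must give the axial 3,4-cis alcohol, whereas borohydride reduction of 2,3-trans-dihydroflavonols generally favours the 3,4-trans diol. A7, with two stereocentres and a sulfinyl group, needs many steps, and the tetrasubstituted diene A8 is hydrolytically labile.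
- Comparison: this road is better on ring-A regiochemistry. The chosen plan answers with a symmetric arene for which the question does not arise at the coupling, with C4 set directly at the carbinol level, and with fewer steps.

Key step: step 8

Remark: flavan numbering (O1, C2–C4, C4a, C5–C8, C8a; ring B primed) is used for ring positions throughout; the titanium-bound intermediate 13 is drawn as the free carbinol that hydrolysis of its titanium alkoxide would give.

Step 1
Reactants: 1 5-methoxybenzene-1,3-diol (5-methoxyresorcinol)
Product: 2 1-methoxy-3,5-bis(methoxymethoxy)benzene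
Conditions: MOMCl, i-Pr2NEt, CH2Cl2, 0 °C → rt
Reagents that add atoms: chloromethyl methyl ether, COCCl
Why: Williamson-type O-alkylation of both phenols with the reactive chloromethyl ether; the acetals are chosen because they are strong ortho-directing groups that can later be removed, and no stereocentre is involved.

Step 2
Reactants: 2 1-methoxy-3,5-bis(methoxymethoxy)benzene; 3 1-bromo-3-methylbut-2-ene (prenyl bromide)
Product: 5 5-methoxy-1,3-bis(methoxymethoxy)-2-(3-methylbut-2-enyl)benzene, via aryllithium 4 (not isolated)
Conditions: n-BuLi, THF, 0 °C → rt; then CuI (10 mol %), 3, −78 °C → rt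
Reagents that add atoms: none
Why: Directed ortho-metalation: the position flanked by two methoxymethoxy groups is the best coordinated and most acidic site, ahead of the two positions flanked by one acetal and the weaker methoxy director; aryllithium 4 is then alkylated by copper-catalysed allylic substitution at the primary carbon of 3 (SN2 rather than SN2').

Step 3
Reactants: 5 5-methoxy-1,3-bis(methoxymethoxy)-2-(3-methylbut-2-enyl)benzene
Product: 6 5-methoxy-2-(3-methylbut-2-enyl)benzene-1,3-diol
Conditions: HCl (1 M in MeOH), rt to 40 °C
Reagents that add atoms: none
Why: Acid-catalysed acetal exchange with methanol (methoxymethyl ether cleavage) at moderate acidity; the trisubstituted alkene is expected to survive because cyclisation of an ortho-prenylphenol to a chroman needs stronger acid or heat.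

Step 4
Reactants: 7 methyl (E)-3-(4-hydroxyphenyl)prop-2-enoate (methyl 4-hydroxycinnamate)
Product: 8 methyl (E)-3-[4-(tert-butyldimethylsilyloxy)phenyl]prop-2-enoate
Conditions: TBSCl, imidazole, DMF, rt
Reagents that add atoms: tert-butyldimethylsilyl chloride, CC(C)(C)[Si](C)(C)Cl
Why: Silylation of the phenol under imidazole/DMF conditions; this silyl ether is the only protecting group carried to the end of the route and leaves under buffered fluoride.

Step 5
Reactants: 8 methyl (E)-3-[4-(tert-butyldimethylsilyloxy)phenyl]prop-2-enoate
Product: 9 (E)-3-[4-(tert-butyldimethylsilyloxy)phenyl]prop-2-en-1-ol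
Conditions: i-Bu2AlH, CH2Cl2, −78 °C; aq. potassium sodium tartrate
Reagents that add atoms: none
Why: 1,2-Reduction of the conjugated ester by the aluminium hydride gives the E-allylic alcohol without touching the aryl silyl ether or the alkene geometry.

Step 6
Reactants: 9 (E)-3-[4-(tert-butyldimethylsilyloxy)phenyl]prop-2-en-1-ol
Product: 10 [(2S,3S)-3-[4-(tert-butyldimethylsilyloxy)phenyl]oxiran-2-yl]methanol
Conditions: Ti(OiPr)4 (10 mol %), L-(+)-diethyl tartrate (12 mol %), t-BuOOH, 4 Å molecular sieves, CH2Cl2, −25 °C
Reagents that add atoms: tert-butyl hydroperoxide, CC(C)(C)OO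
Why: Katsuki–Sharpless asymmetric epoxidation; with L-(+)-diethyl tartrate an E-3-arylallyl alcohol is epoxidised on the face that gives the (2S,3S)-epoxy alcohol, which fixes the future C3 and, before its inversion, the future C2; sieves, catalytic titanium and low temperature limit opening of the electron-rich benzylic epoxide.

Step 7
Reactants: 10 [(2S,3S)-3-[4-(tert-butyldimethylsilyloxy)phenyl]oxiran-2-yl]methanol
Product: 11 (2R,3S)-3-[4-(tert-butyldimethylsilyloxy)phenyl]oxirane-2-carbaldehyde
Conditions: SO3·pyridine, DMSO, Et3N, CH2Cl2, 0 °C
Reagents that add atoms: none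
Why: Parikh–Doering oxidation (activated dimethyl sulfoxide) under basic, non-aqueous conditions converts the primary alcohol into the aldehyde without opening or epimerising the epoxide; the descriptor at C2 changes from S to R only because the formyl group outranks C3.

Step 8
Reactants: 6 5-methoxy-2-(3-methylbut-2-enyl)benzene-1,3-diol; 11 (2R,3S)-3-[4-(tert-butyldimethylsilyloxy)phenyl]oxirane-2-carbaldehyde
Product: 14 (2R,3S,4S)-2-[4-(tert-butyldimethylsilyloxy)phenyl]-5-methoxy-8-(3-methylbut-2-enyl)-3,4-dihydro-2H-chromene-3,4,7-triol, via aryloxytitanium triisopropoxide 12 (not isolated), via epoxy carbinol titanium alkoxide 13 (not isolated)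
Conditions: 6 (1.5 equiv), Ti(OiPr)4 (1.5 equiv), toluene, rt, i-PrOH removed by evaporation; then 11, CH2Cl2–toluene, −40 °C → rt; aq. potassium sodium tartrate
Reagents that add atoms: none
Why: Proposed new method: exchange of one isopropoxide of Ti(OiPr)4 for a phenol oxygen of 6 gives aryloxytitanium 12, which binds the aldehyde of 11 at titanium and delivers the carbonyl carbon to the free ortho carbon (the future C4a) through a six-membered cyclic transition state, giving the titanium alkoxide of epoxy carbinol 13 (C4a–C4). The closest known reactions are the ortho-selective hydroxyalkylation of titanium and magnesium phenoxides with chiral α-oxygenated aldehydes and, separately, the acid- or Lewis-acid-promoted 6-endo opening of 3-aryl epoxides by an ortho phenol to give 2,3-trans-flavan-3-ols; running both on an epoxy aldehyde in one flask is the untested part. C4 is set by 1,2-induction from the epoxide carbon that becomes C3: with a monodentate, non-chelating aryloxide of tetravalent titanium the Felkin–Anh (polar, Cornforth-like) transition state holds the epoxide C–O bond anti to the incoming arene, which gives the erythro carbinol and hence the 3,4-cis (4S) diol. Ring C then closes by 6-endo-tet attack of O1 on the benzylic epoxide carbon (O1–C2), the titanium alkoxide at C4 activating the epoxide oxygen as in titanium-mediated C3-selective openings of 2,3-epoxy alcohols; backside attack inverts this carbon from S to R and, starting from the trans epoxide, gives the 2,3-trans ring. The step needs ortho regioselectivity, which the Ti–O tether and the equivalence of the two OH/CH pairs of 6 supply (C2 of 6 is blocked by prenyl), erythro selectivity at C4, and 6-endo over 5-exo opening, which the cation-stabilising 4-silyloxyphenyl group and the chelate both favour. C3 is carried over unchanged from 11. An excess of 6 limits a second hydroxyalkylation at C6, and removing isopropanol before 11 is added keeps it from opening the epoxide.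

Step 9
Reactants: 14 (2R,3S,4S)-2-[4-(tert-butyldimethylsilyloxy)phenyl]-5-methoxy-8-(3-methylbut-2-enyl)-3,4-dihydro-2H-chromene-3,4,7-triol
Product: 15 (2R,3S,4S)-2-(4-hydroxyphenyl)-5-methoxy-8-(3-methylbut-2-enyl)-3,4-dihydro-2H-chromene-3,4,7-triol (5-O-methyl-8-prenylafzelechin-4β-ol)
Conditions: Bu4NF, AcOH, THF, 0 °C
Reagents that add atoms: none
Why: Fluoride cleavage of the aryl silyl ether; acetic acid buffers the phenoxide so that neither the C4 carbinol nor the C2–O1 bond meets strong base or acid, and no stereocentre is touched.

Compound list

1 | 5-methoxybenzene-1,3-diol (5-methoxyresorcinol) | COc1cc(O)cc(O)c1 | starting material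
2 | 1-methoxy-3,5-bis(methoxymethoxy)benzene | COCOc1cc(OC)cc(OCOC)c1 | intermediate
3 | 1-bromo-3-methylbut-2-ene (prenyl bromide) | CC(C)=CCBr | starting material
4 | [4-methoxy-2,6-bis(methoxymethoxy)phenyl]lithium | [Li]c1c(OCOC)cc(OC)cc1OCOC | intermediate (not isolated)
5 | 5-methoxy-1,3-bis(methoxymethoxy)-2-(3-methylbut-2-enyl)benzene | COCOc1cc(OC)cc(OCOC)c1CC=C(C)C | intermediate
6 | 5-methoxy-2-(3-methylbut-2-enyl)benzene-1,3-diol | COc1cc(O)c(CC=C(C)C)c(O)c1 | intermediate
7 | methyl (E)-3-(4-hydroxyphenyl)prop-2-enoate | COC(=O)/C=C/c1ccc(O)cc1 | starting material
8 | methyl (E)-3-[4-(tert-butyldimethylsilyloxy)phenyl]prop-2-enoate | COC(=O)/C=C/c1ccc(O[Si](C)(C)C(C)(C)C)cc1 | intermediate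
9 | (E)-3-[4-(tert-butyldimethylsilyloxy)phenyl]prop-2-en-1-ol | OC/C=C/c1ccc(O[Si](C)(C)C(C)(C)C)cc1 | intermediate
10 | [(2S,3S)-3-[4-(tert-butyldimethylsilyloxy)phenyl]oxiran-2-yl]methanol | OC[C@@H]1O[C@H]1c1ccc(O[Si](C)(C)C(C)(C)C)cc1 | intermediate
11 | (2R,3S)-3-[4-(tert-butyldimethylsilyloxy)phenyl]oxirane-2-carbaldehyde | O=C[C@@H]1O[C@H]1c1ccc(O[Si](C)(C)C(C)(C)C)cc1 | intermediate
12 | [3-hydroxy-5-methoxy-2-(3-methylbut-2-enyl)phenoxy]tri(propan-2-yloxy)titanium | COc1cc(O)c(CC=C(C)C)c(O[Ti](OC(C)C)(OC(C)C)OC(C)C)c1 | intermediate (not isolated)
13 | (S)-[2,4-dihydroxy-6-methoxy-3-(3-methylbut-2-enyl)phenyl]{(2S,3S)-3-[4-(tert-butyldimethylsilyloxy)phenyl]oxiran-2-yl}methanol, held in the flask as its titanium alkoxide | COc1cc(O)c(CC=C(C)C)c(O)c1[C@H](O)[C@@H]1O[C@H]1c1ccc(O[Si](C)(C)C(C)(C)C)cc1 | intermediate (not isolated)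
14 | (2R,3S,4S)-2-[4-(tert-butyldimethylsilyloxy)phenyl]-5-methoxy-8-(3-methylbut-2-enyl)-3,4-dihydro-2H-chromene-3,4,7-triol | COc1cc(O)c(CC=C(C)C)c2c1[C@H](O)[C@H](O)[C@@H](c1ccc(O[Si](C)(C)C(C)(C)C)cc1)O2 | intermediate
15 | (2R,3S,4S)-2-(4-hydroxyphenyl)-5-methoxy-8-(3-methylbut-2-enyl)-3,4-dihydro-2H-chromene-3,4,7-triol | COc1cc(O)c(CC=C(C)C)c2c1[C@H](O)[C@H](O)[C@@H](c1ccc(O)cc1)O2 | target

Total steps: 9. Longest linear sequence: 6 steps (7 → 8 → 9 → 10 → 11 → 14 → 15, steps 4 to 9); the arene branch (steps 1 to 3) joins at step 8.

Steps least certain to work

Step 8 (key step, the proposed new method). Four things may go wrong: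
- Loss of facial control at the aldehyde: a titanium centre that binds the carbonyl and epoxide oxygens together would reverse the induction toward the threo carbinol and the 3,4-trans diol.
- Opening of the activated benzylic epoxide by isopropoxide or by the nucleophilic arene carbon before O1 can attack.
- Ionisation at C4 of the electron-rich carbinol under the Lewis acid, with epimerisation or capture by a second molecule of 6.
- A second hydroxyalkylation at C6.

The fallback uses known reactions only, sets out from 6 and 11 and returns at 15. It makes the C4a–C4 bond with an aryllithium and closes the ring separately. Compound 6 is silylated (TBSCl, imidazole, DMF) to 1,3-bis(tert-butyldimethylsilyloxy)-5-methoxy-2-(3-methylbut-2-enyl)benzene F1. N-Bromosuccinimide in CH2Cl2 at low temperature then brominates one of the two equivalent free ring positions to give 1-bromo-2,4-bis(tert-butyldimethylsilyloxy)-6-methoxy-3-(3-methylbut-2-enyl)benzene F2. Bromine–lithium exchange with t-BuLi at −78 °C (kept cold to avoid O-to-C silyl migration) and addition to 11 is an organolithium addition to an α,β-epoxy aldehyde with Felkin–Anh preference, and the epimers are separable at this stage. It gives (S)-[2,4-bis(tert-butyldimethylsilyloxy)-6-methoxy-3-(3-methylbut-2-enyl)phenyl]{(2S,3S)-3-[4-(tert-butyldimethylsilyloxy)phenyl]oxiran-2-yl}methanol F3. Bu4NF buffered with AcOH removes the three silyl groups to give (S)-[2,4-dihydroxy-6-methoxy-3-(3-methylbut-2-enyl)phenyl][(2S,3S)-3-(4-hydroxyphenyl)oxiran-2-yl]methanol F4. Its freed O1 opens the para-hydroxybenzylic epoxide in the 6-endo mode known from flavan-3-ol syntheses, with a trace of pyridinium p-toluenesulfonate if closure is slow, and gives 15 directly.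

Step 6. The product epoxide may be opened at the benzylic carbon by titanium-bound alkoxide, tartrate or hydroperoxide during reaction or work-up, because the 4-silyloxyphenyl group stabilises positive charge there. This lowers recovery and can erode optical purity through reversible C–O cleavage. The fallback sets out from 9 and returns at 10. It is an epoxidation by a chiral dioxirane without any Lewis acid: KHSO5, K2CO3 buffer (pH about 10), MeCN/dimethoxymethane/water, 0 °C, with 1,2:4,5-di-O-isopropylidene-β-L-erythro-2,3-hexodiulo-2,6-pyranose as the ketone catalyst. The D-fructose-derived ketone gives R,R epoxides from E-1-arylalkenes, so its L-enantiomer is needed for the (2S,3S) series. No new compound is involved.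

Step 2. Metalation may occur at the positions between one acetal and the methoxy group as well as between the two acetals, and the alkylation may suffer allylic transposition (attack at the tertiary end of the prenyl unit). The fallback sets out from 1 and 3, returns at 6 and replaces steps 1 to 3. It is a direct C-prenylation of the unprotected phenoxide of 1 with 3 in aqueous KOH at 0 °C to rt, the classical C-alkylation of phloroglucinol-type phenoxides. It reaches 6 in one step but unselectively, so 6 must be separated by chromatography from ring-isomeric, O-alkylated and doubly alkylated material. This is tolerable because both reactants are inexpensive.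

Step 3. The prenyl group may cyclise onto an ortho phenol under the acid (chroman formation), or methanol or HCl may add across the trisubstituted alkene while the acetals are cleaved. The fallback sets out from 1, returns at 6 and replaces the acid-labile acetal by a fluoride-labile one. Compound 1 is alkylated with 2-(trimethylsilyl)ethoxymethyl chloride and i-Pr2NEt to 1-methoxy-3,5-bis{[2-(trimethylsilyl)ethoxy]methoxy}benzene F5. F5 is lithiated and prenylated with 3 as in step 2 to give 5-methoxy-2-(3-methylbut-2-enyl)-1,3-bis{[2-(trimethylsilyl)ethoxy]methoxy}benzene F6. Bu4NF in THF/DMPU at 50–70 °C then cleaves both acetals by fragmentation and gives 6 without acid.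

Further compounds

F1 | step 8 | 1,3-bis(tert-butyldimethylsilyloxy)-5-methoxy-2-(3-methylbut-2-enyl)benzene | COc1cc(O[Si](C)(C)C(C)(C)C)c(CC=C(C)C)c(O[Si](C)(C)C(C)(C)C)c1
F2 | step 8 | 1-bromo-2,4-bis(tert-butyldimethylsilyloxy)-6-methoxy-3-(3-methylbut-2-enyl)benzene | COc1cc(O[Si](C)(C)C(C)(C)C)c(CC=C(C)C)c(O[Si](C)(C)C(C)(C)C)c1Br
F3 | step 8 | (S)-[2,4-bis(tert-butyldimethylsilyloxy)-6-methoxy-3-(3-methylbut-2-enyl)phenyl]{(2S,3S)-3-[4-(tert-butyldimethylsilyloxy)phenyl]oxiran-2-yl}methanol | COc1cc(O[Si](C)(C)C(C)(C)C)c(CC=C(C)C)c(O[Si](C)(C)C(C)(C)C)c1[C@H](O)[C@@H]1O[C@H]1c1ccc(O[Si](C)(C)C(C)(C)C)cc1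
F4 | step 8 | (S)-[2,4-dihydroxy-6-methoxy-3-(3-methylbut-2-enyl)phenyl][(2S,3S)-3-(4-hydroxyphenyl)oxiran-2-yl]methanol | COc1cc(O)c(CC=C(C)C)c(O)c1[C@H](O)[C@@H]1O[C@H]1c1ccc(O)cc1
F0 | step 6 | none | none
F0 | step 2 | none | none
F5 | step 3 | 1-methoxy-3,5-bis{[2-(trimethylsilyl)ethoxy]methoxy}benzene | COc1cc(OCOCC[Si](C)(C)C)cc(OCOCC[Si](C)(C)C)c1
F6 | step 3 | 5-methoxy-2-(3-methylbut-2-enyl)-1,3-bis{[2-(trimethylsilyl)ethoxy]methoxy}benzene | COc1cc(OCOCC[Si](C)(C)C)c(CC=C(C)C)c(OCOCC[Si](C)(C)C)c1
A1 | alternative 1 | [2-hydroxy-6-methoxy-4-(methoxymethoxy)-3-(3-methylbut-2-enyl)phenyl] [(4R,5S)-5-[4-(methoxymethoxy)phenyl]-2,2-dimethyl-1,3-dioxolan-4-yl] ketone | COc1cc(OCOC)c(CC=C(C)C)c(O)c1C(=O)[C@@H]1OC(C)(C)O[C@H]1c1ccc(OCOC)cc1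
A2 | alternative 1 | 3-methoxy-5-(methoxymethoxy)-6-(3-methylbut-2-enyl)-2-(trimethylsilyl)phenyl trifluoromethanesulfonate | COc1cc(OCOC)c(CC=C(C)C)c(OS(=O)(=O)C(F)(F)F)c1[Si](C)(C)C
A3 | alternative 1 | (4R,5S)-5-[4-(methoxymethoxy)phenyl]-2,2-dimethyl-1,3-dioxolane-4-carboxylic acid | OC(=O)[C@@H]1OC(C)(C)O[C@H]1c1ccc(OCOC)cc1
A4 | alternative 2 | 3,4-cis cyclic carbonate of 8-bromo-7,4'-bis-O-(tert-butyldimethylsilyl)-5-O-methylafzelechin-4β-ol | COc1cc(O[Si](C)(C)C(C)(C)C)c(Br)c2c1[C@@H]3OC(=O)O[C@@H]3[C@@H](c1ccc(O[Si](C)(C)C(C)(C)C)cc1)O2
A5 | alternative 2 | tert-butyl (2R,3S)-8-bromo-7-(tert-butyldimethylsilyloxy)-2-[4-(tert-butyldimethylsilyloxy)phenyl]-5-methoxy-3,4-dihydro-2H-chromen-3-yl carbonate | COc1cc(O[Si](C)(C)C(C)(C)C)c(Br)c2c1C[C@H](OC(=O)OC(C)(C)C)[C@@H](c1ccc(O[Si](C)(C)C(C)(C)C)cc1)O2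
A6 | alternative 3 | (2R,3R)-3-(tert-butyldimethylsilyloxy)-2-[4-(tert-butyldimethylsilyloxy)phenyl]-7-hydroxy-5-methoxy-8-(3-methylbut-2-enyl)-2,3-dihydro-4H-chromen-4-one | COc1cc(O)c(CC=C(C)C)c2c1C(=O)[C@H](O[Si](C)(C)C(C)(C)C)[C@@H](c1ccc(O[Si](C)(C)C(C)(C)C)cc1)O2
A7 | alternative 3 | (2R,3R)-3-(tert-butyldimethylsilyloxy)-2-[4-(tert-butyldimethylsilyloxy)phenyl]-5-(phenylsulfinyl)-2,3-dihydro-4H-pyran-4-one | O=C1[C@H](O[Si](C)(C)C(C)(C)C)[C@@H](c2ccc(O[Si](C)(C)C(C)(C)C)cc2)OC=C1S(=O)c1ccccc1
A8 | alternative 3 | [(1,1-dimethoxy-7-methylocta-1,3,6-trien-3-yl)oxy]trimethylsilane | COC(OC)=CC(O[Si](C)(C)C)=CCC=C(C)C
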